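## Structural features

The target is a germacranolide: a ten-membered carbocycle (C1–C10) with two E trisubstituted alkenes, C1=C10 (methyl C14 on C10) and C4=C5 (C15H2O on C4, cis to C6), trans-fused across C7–C8 to an α-methylene-γ-butyrolactone (C11=C13, C12 carbonyl, ring oxygen on C8). Three contiguous stereocentres sit on the C5–C9 bridge: C6 (R, isovalerate), C7 (R) and C8 (S, lactone oxygen), with O6, the C7–C11 bond and O8 alternately trans on the ring. The fourth, C3 (R, free hydroxyl), stands alone on the far side of C4=C5, next to the C15 isovalerate. The fragile parts are the α-methylene lactone (a Michael acceptor), the two allylic esters (acyl shift to the free C3 or C8 oxygen), and the 1,5-diene of the medium ring (transannular cyclisation in acid, Cope rearrangement on heating). The real difficulty is closing a strained (E,E)-cyclodeca-1,5-diene while fixing C6 and C7 relative to C8 on a mobile ring and keeping five oxygen functions (C3, C6, C8, C12, C15) apart. The key step uses the unit O–C6–C7–C11(=C13): C6 is a carbinol carbon allylic to C4=C5 and homoallylic to C11=C13, the imprint of a [2,3]-Wittig shift of a C6–O–C13 diallylic ether. Run transannularly, that shift converts a 13-membered ether, easy to close by O-alkylation, into the ten-membered ring with C6–OH, C7 and the exocyclic methylene already in place.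

## Logic of the disconnections

30 ⇒ 29. The C15–O acyl bond is cut last. The primary allylic C15 hydroxyl of 29 is the only unhindered hydroxyl, so this ester never has to pass through base or fluoride. The gain is that O3 and O15 can travel together under one group. The forward acylation must choose C15–OH over the secondary C3–OH.

29 ⇒ 28. The two acetal C–O bonds (O3 and O15 to the isopropylidene carbon) are cut. One six-membered acetal masks both oxygens and is inert to organolithium, fluoride and oxoammonium reagents. Its removal must be mild enough for the methylene lactone and the C6 ester.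

28 ⇒ 25 (through 26 and 27). The O8–C12 lactone bond is cut and C12 is returned to the alcohol level. An ester or lactone cannot survive the carbanion step, while the 2-methylene-1,4-diol of 25 is exactly what the ring contraction delivers after desilylation. The oxidation must select the primary allylic C12–OH and stop at the lactone; O6 is acylated beforehand so that only O8 can close the ring.

25 ⇒ 24 ⇒ 23. The two Si–O bonds (O8, O12) and the O6 acyl bond are cut. This returns to the free C6 alcohol with every other oxygen masked. The forward acylation meets a hindered secondary alcohol, and the desilylation must not trigger an acyl shift from O6 to O8.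

23 ⇒ 21 (through 22). C6–C7 is cut and O–C13 re-formed: the retro-[2,3]-Wittig move. The ten-membered ring becomes a 13-membered diallylic ether and the stereocentres C6 and C7 disappear, leaving only C3 and C8. The forward step needs lithiation at C6 only, an anti C6/C7 outcome, and the correct face of C7 relative to C8. Three design choices serve these needs:
- C12 carries a triisopropylsilyl ether. It shields the C13 and C12 protons from the base and does not migrate to a neighbouring alkoxide, which would swap the roles of the C12 and C13 arms.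
- The only Lewis-basic ether oxygens (the acetal) sit beside C6, so the base is held there.
- C15–H and C3–H are locked in the dioxane, where the axial hydrogens are screened by the axial acetal methyl and the equatorial C15–H lies in the alkene plane.

21 ⇒ 20. The O–C13 bond is cut, giving an open chain with C6–OH and a C13 chloride. C13 is the electrophile so that no alkoxide is ever generated next to the C12 silyl ether. The forward step is a 13-membered Williamson closure that needs high dilution and SN2 rather than SN2' attack.

20 ⇒ 19 ⇒ 17 + 18. C4=C5 is cut and C6 is taken to the ester level. The dioxanone 17 carries C3, C4 and C15 with the acetal already in place. The olefination must put C6 trans to C3 and must not epimerise C3, which is α to the ketone.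

17 ⇒ 16 ⇒ 14 + 11, and 14 ⇒ 12 + 13. C2–C3 is cut. The chiral-hydrazone alkylation sets C3 by auxiliary control and joins the whole C1–C2/C7–C14 chain in one step. The azaenolate must choose the C2 chloride of 11 over the C13 chloride.

11 ⇒ 10 ⇒ 9 ⇒ 8. Both C–Cl bonds go back to C–OH, the alcohols to an ester (C13) and an acetate (C2), and the O8 silyl ether to the free alcohol. One hydride reduction therefore frees both allylic alcohols and one operation chlorinates both. The reduction must leave the silyl ethers in place and the chlorination must not transpose the allyl systems.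

8 ⇒ 7 ⇒ 5 + 3 (through 6). C7=C11 and the C8–O bond are cut. An organocatalytic α-oxygenation sets C8 on a simple aldehyde, and the olefination brings C11, C12 and C13 with the two arms already different (ester against silyl ether). The olefination must be E so that the ester carbon is the arm trans to C8.

5 ⇒ 4 and 3 ⇒ 1 + 2. The aldehyde carbon C7 comes from cleaving the remote alkene of 4, which supplies C1=C10 with the right geometry, C14, C2 and C7–C9. The C11–C12 bond of 3 comes from C-alkylation of 1 with 2. The ozonolysis must spare the alkene next to the acetate, and the alkylation must stop at the mono-adduct.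

## Other disconnections considered

Alternative 1: The cut is C9–C10 together with the lactone bond O8–C12. The open-chain substrate A1 holds a terminal C8–C9 epoxide, an E vinyl iodide at C10 and a C12 ester on C11. NiI2 with 4,4′-di-tert-butyl-2,2′-bipyridine, NaI, Et3NHCl and Zn would open the epoxide at C9, join that carbon to C10 with retention of alkene geometry, and let O8 close onto C12 to give the tris-silyl lactone A2.
- In its favour: C3, C6, C7 and C8 are all set before the ring exists, so no stereocentre depends on the conformation of a macrocycle. On this point it is better than the chosen plan, where C6 and C7 rest on transannular selection.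
- Also in its favour: ring and lactone form in one operation, and the two silyl ethers that become isovalerates (O6, O15) can be freed and acylated together, which is at least the equal of the chosen end game.
- Against it: the ten-membered (E,E)-ring must close end to end through an organonickel or radical intermediate, which costs entropy and strain and competes with reduction of the iodide and with dimerisation. The chosen plan avoids this with a five-centre shift inside a preformed ring.
- Against it: A2 lacks C13, so an α-methylenation of the lactone must follow, and A1 needs four stereocentres built by acyclic control.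
- Overall: the reaction type is established between two molecules, but its use to close a medium ring is a longer extrapolation than the ring contraction, and the route would likely be longer.

Alternative 2: The cut rejoins C5 and C10, turning the triene A4 into the trans-fused eudesmane dienol silyl ether A3. Irradiation at 254–300 nm and −78 °C would open ring A by conrotatory 6π cleavage of C5–C10.
- In its favour: there is no macrocyclisation at all, and both ring alkenes (C1=C10, C4=C5) take their E geometry from orbital symmetry and the trans ring fusion. On alkene geometry this is the equal of the chosen plan.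
- Also in its favour: C6, C7 and C8 are set on a rigid chair decalin, which is better than setting C6 and C7 on a macrocycle.
- Against it: the opening is a photoequilibrium, the triene can reclose thermally to a cis-fused decalin, and the methylene lactone and dienol ether absorb in the same region.
- Against it: after opening, the dienol ether must be hydrolysed to the C3 enone and the ketone reduced to 3R on a flexible ring beside the methylene lactone. C3 is then set last and by substrate control, whereas the chosen plan sets it early by an auxiliary.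
- Against it: making A3 with oxygen at C3, C6, C8 and C15 plus the methylene lactone is long.
- A correction of the descriptor: the central C2=C3 bond of A4 is cis within the ring but 2E by the sequence rule, because the silyloxy group outranks C4.

Alternative 3: The cut is C5–C6. ZnMe2 with a chiral bis(prolinol)phenol ligand would turn the terminal alkyne of A5 into a zinc acetylide that adds to the C6 aldehyde, closing the ten-membered enyne A6 and setting C6.
- In its favour: C6 is set by the catalyst, not by the substrate, which is better than the chosen plan on that centre. The alkyne also allows late introduction of C15.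
- Against it: four collinear atoms (C3–C4≡C5–C6) must fit into a ten-membered ring that also holds an E alkene, and the catalyst works best concentrated while the ring closure needs dilution.
- Against it: A5 is an α-branched β,γ-unsaturated aldehyde whose C7 centre can epimerise or move into conjugation under the basic zinc conditions.
- Against it: A6 still needs a regio- and stereoselective trans-addition (H to C5, C15 to C4) between two propargylic oxygens, and the C7/C8 pair must be built by acyclic control.
- Overall: equal in convergence, weaker in ring-closure probability and in step count after the key step.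

Key step: step 14

Remarks on the chemistry (assumptions):
- Germacrane numbering (C1–C15) is used for every intermediate.
- The spatial arrangement at C7 never changes, but its sequence-rule descriptor does: 7S in 23 and 24, 7R from 25 on. Likewise C7=C11 of 21 is Z by the sequence rule although C8 is trans to C13.
- The copper-catalysed N–O cleavage of step 4 is taken to release the PhN fragment as azobenzene.

## Route

Step 1
Reactants: 1 triethyl phosphonoacetate; 2 (chloromethoxy)triisopropylsilane
Product: 3 ethyl 2-(diethoxyphosphoryl)-3-[(triisopropylsilyl)oxy]propanoate (racemic)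
Conditions: NaH (1.0 equiv), THF, 0 °C; then 2, 0 °C → rt (1 in slight excess)
Reagents that add atoms: none
Why: C-alkylation of the sodium phosphonoacetate by an α-chloro ether, the same reaction type as the alkoxymethylation of malonates; it brings in C12 already as its silyl ether, and the α-centre is irrelevant because it is deprotonated in step 3.

Step 2
Reactants: 4 geranyl acetate
Product: 5 (4E)-6-acetoxy-4-methylhex-4-enal
Conditions: O3 (1.0 equiv), CH2Cl2, −78 °C; then Me2S, −78 °C → rt
Reagents that add atoms: ozone, [O-][O+]=O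
Why: Chemoselective ozonolysis; the remote trisubstituted alkene is more electron-rich than the one deactivated by the allylic acetate, so one equivalent of ozone should cleave only the isopropylidene end and leave the E alkene that becomes C1=C10.

Step 3
Reactants: 5 (4E)-6-acetoxy-4-methylhex-4-enal; 3 ethyl 2-(diethoxyphosphoryl)-3-[(triisopropylsilyl)oxy]propanoate
Product: 7 ethyl (2E,4S,6E)-8-acetoxy-6-methyl-4-[(phenylamino)oxy]-2-{[(triisopropylsilyl)oxy]methyl}octa-2,6-dienoate, via α-anilinooxy aldehyde 6 (not isolated)
Conditions: D-proline (25 mol %), PhNO (1.0 equiv), MeCN, −20 °C; then 3, LiCl, DBU, 0 °C → rt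
Reagents that add atoms: nitrosobenzene, O=Nc1ccccc1
Why: Proline-catalysed α-aminoxylation through the E enamine, with the carboxylic acid steering nitrosobenzene to one face, sets C8 (D-proline gives the 2S aldehyde); the in-situ Horner–Wadsworth–Emmons olefination with the α-branched phosphonate should place the ester trans to C8, so the ester carbon becomes C13 and the silyloxymethyl arm C12.

Step 4
Reactants: 7 ethyl (2E,4S,6E)-8-acetoxy-6-methyl-4-[(phenylamino)oxy]-2-{[(triisopropylsilyl)oxy]methyl}octa-2,6-dienoate
Product: 8 ethyl (2E,4S,6E)-8-acetoxy-4-hydroxy-6-methyl-2-{[(triisopropylsilyl)oxy]methyl}octa-2,6-dienoate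
Conditions: Cu(OAc)2·H2O (30 mol %), EtOH, rt
Reagents that add atoms: none
Why: Copper-catalysed cleavage of the weak N–O bond frees the C8 hydroxyl under neutral conditions; any Z enoate would lactonise to a butenolide here and be removed, which the E isomer cannot do.

Step 5
Reactants: 8 ethyl (2E,4S,6E)-8-acetoxy-4-hydroxy-6-methyl-2-{[(triisopropylsilyl)oxy]methyl}octa-2,6-dienoate
Product: 9 ethyl (2E,4S,6E)-8-acetoxy-4-[(tert-butyldimethylsilyl)oxy]-6-methyl-2-{[(triisopropylsilyl)oxy]methyl}octa-2,6-dienoate
Conditions: TBSOTf, 2,6-lutidine, CH2Cl2, −78 → 0 °C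
Reagents that add atoms: tert-butyldimethylsilyl triflate, CC(C)(C)[Si](C)(C)OS(=O)(=O)C(F)(F)F
Why: Silylation of a hindered secondary allylic alcohol with a silyl triflate and a non-nucleophilic base; the ester, acetate and triisopropylsilyl ether are inert.

Step 6
Reactants: 9 ethyl (2E,4S,6E)-8-acetoxy-4-[(tert-butyldimethylsilyl)oxy]-6-methyl-2-{[(triisopropylsilyl)oxy]methyl}octa-2,6-dienoate
Product: 10 (2Z,4S,6E)-4-[(tert-butyldimethylsilyl)oxy]-6-methyl-2-{[(triisopropylsilyl)oxy]methyl}octa-2,6-diene-1,8-diol
Conditions: i-Bu2AlH (5 equiv), CH2Cl2, −78 → −20 °C; aq. potassium sodium tartrate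
Reagents that add atoms: none
Why: 1,2-Reduction of the conjugated ester and reductive removal of the acetate in one operation give the two primary allylic alcohols (C13 and C2); the aluminium alkoxide formed at low temperature does not move the triisopropylsilyl group.

Step 7
Reactants: 10 (2Z,4S,6E)-4-[(tert-butyldimethylsilyl)oxy]-6-methyl-2-{[(triisopropylsilyl)oxy]methyl}octa-2,6-diene-1,8-diol
Product: 11 (2E,4S,6E)-4-[(tert-butyldimethylsilyl)oxy]-1,8-dichloro-6-methyl-2-{[(triisopropylsilyl)oxy]methyl}octa-2,6-diene
Conditions: MsCl, LiCl, 2,4,6-collidine, DMF, 0 °C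
Reagents that add atoms: lithium chloride, [Li+].[Cl-]; methanesulfonyl chloride, CS(=O)(=O)Cl (either may supply the chloride)
Why: In-situ mesylation and SN2 displacement by chloride, the standard conversion of primary allylic alcohols (geraniol-type included) into allylic chlorides without allylic transposition.

Step 8
Reactants: 12 2,2-dimethyl-1,3-dioxan-5-one; 13 (R)-1-amino-2-(methoxymethyl)pyrrolidine (RAMP)
Product: 14 (2R)-N-(2,2-dimethyl-1,3-dioxan-5-ylidene)-2-(methoxymethyl)pyrrolidin-1-amine
Conditions: toluene, 4 Å molecular sieves, 60 °C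
Reagents that add atoms: none
Why: Hydrazone condensation of the symmetrical ketone with the chiral hydrazine; the water is taken up by the sieves.

Step 9
Reactants: 14 (2R)-N-(2,2-dimethyl-1,3-dioxan-5-ylidene)-2-(methoxymethyl)pyrrolidin-1-amine; 11 (2E,4S,6E)-4-[(tert-butyldimethylsilyl)oxy]-1,8-dichloro-6-methyl-2-{[(triisopropylsilyl)oxy]methyl}octa-2,6-diene
Product: 16 (2R)-N-[(4R)-4-{(2E,5S,6E)-5-[(tert-butyldimethylsilyl)oxy]-8-chloro-3-methyl-7-{[(triisopropylsilyl)oxy]methyl}octa-2,6-dien-1-yl}-2,2-dimethyl-1,3-dioxan-5-ylidene]-2-(methoxymethyl)pyrrolidin-1-amine, via lithium azaenolate 15 (not isolated)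
Conditions: t-BuLi (1.0 equiv), THF, −78 °C; then 11 (1.0 equiv), −100 → −40 °C
Reagents that add atoms: none
Why: RAMP-hydrazone alkylation: the methoxy-chelated lithium azaenolate is alkylated on the face away from the pyrrolidine side arm, and the R auxiliary gives 4R on the dioxane (C3 R), the mirror image of the sense known for the S auxiliary. The C2 chloride (unhindered, on a γ,γ-dialkyl allyl unit) should react far faster than the C13 chloride, which is flanked by the fully substituted C11 with its silyloxymethyl group.

Step 10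
Reactants: 16 (the alkylated hydrazone)
Product: 17 (4R)-4-{(2E,5S,6E)-5-[(tert-butyldimethylsilyl)oxy]-8-chloro-3-methyl-7-{[(triisopropylsilyl)oxy]methyl}octa-2,6-dien-1-yl}-2,2-dimethyl-1,3-dioxan-5-one
Conditions: sat. aq. oxalic acid, Et2O, rt (two phases)
Reagents that add atoms: water, O
Why: Mild two-phase hydrolysis of the hydrazone, the standard racemisation-free cleavage for α-alkylated dioxanones; acetal, silyl ethers and allylic chloride stay intact, and the auxiliary is recovered from the aqueous phase.

Step 11
Reactants: 17 (the dioxanone); 18 ethyl (triphenylphosphoranylidene)acetate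
Product: 19 ethyl (2E)-2-[(4R)-4-{(2E,5S,6E)-5-[(tert-butyldimethylsilyl)oxy]-8-chloro-3-methyl-7-{[(triisopropylsilyl)oxy]methyl}octa-2,6-dien-1-yl}-2,2-dimethyl-1,3-dioxan-5-ylidene]acetate
Conditions: toluene, 40 °C
Reagents that add atoms: none
Why: Wittig olefination of an activated α,α′-dioxygenated ketone with a stabilised, non-basic ylide, so C3 should not epimerise; allylic 1,3-strain with the C3 substituent directs the ester to the C15 side, giving C6 trans to C3.

Step 12
Reactants: 19 (the dioxanylidene ester)
Product: 20 (2E)-2-[(4R)-4-{(2E,5S,6E)-5-[(tert-butyldimethylsilyl)oxy]-8-chloro-3-methyl-7-{[(triisopropylsilyl)oxy]methyl}octa-2,6-dien-1-yl}-2,2-dimethyl-1,3-dioxan-5-ylidene]ethan-1-ol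
Conditions: i-Bu2AlH (2.5 equiv), CH2Cl2, −78 °C; aq. potassium sodium tartrate
Reagents that add atoms: none
Why: 1,2-Reduction of the conjugated ester to the allylic alcohol (C6–OH); a primary allylic chloride is not reduced by this hydride at −78 °C.

Step 13
Reactants: 20 (the C6 alcohol / C13 chloride)
Product: 21 (3R,8S)-13-membered diallylic ether: oxygen bridging C6 and C13; C1=C10 E, C4=C5 with C3 trans to C6, C7=C11 with C8 trans to C13; tert-butyldimethylsilyl ether on O8, triisopropylsilyloxymethyl (C12) on C11, O3 and O15 joined as the isopropylidene acetal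
Conditions: NaH (3 equiv), n-Bu4NI (0.2 equiv), THF, 0.002 M (syringe-pump addition), 50 °C
Reagents that add atoms: none
Why: Intramolecular Williamson etherification, SN2 attack of the C6 alkoxide on the primary allylic chloride with iodide catalysis; high dilution, two E alkenes and the dioxane favour the 13-membered ring, and no silyl ether lies next to the alkoxide.

Step 14
Reactants: 21 (the 13-membered diallylic ether)
Product: 23 (3R,6R,7S,8S)-ten-membered alcohol: germacra-1(10)E,4E,11(13)-triene with free 6-OH, 7-[3-(triisopropylsilyloxy)prop-1-en-2-yl], 8-O-tert-butyldimethylsilyl and 3,15-O-isopropylidene; H6/H7 trans, H7/H8 trans, via C6-lithiated ether 22 (not isolated)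
Conditions: n-BuLi (2.5 equiv), THF, −78 → −30 °C; sat. aq. NH4Cl at −78 °C
Reagents that add atoms: none
Why: n-BuLi, held by the ring ether oxygen and the nearby acetal oxygen on C15, removes a C6 proton to give the α-oxy allyllithium 22, whose C6 attacks C7 suprafacially through a five-membered envelope (C6, O, C13, C11, C7), forming C6–C7, moving the alkene to C11=C13 and breaking O–C13. The closest known reaction type is the transannular [2,3]-Wittig ring contraction of 13-membered diallylic ethers to ten-membered (E,E)-dienols of the germacrane family. The carbocycle is closed by transannular bond formation inside the preformed 13-membered ring (loss of O, C13 and C11 from the ring), a five-centre sigmatropic closure and not an end-to-end cyclisation. C6 relative to C7 is set by the alkene geometry: with C8 trans to C13 and the C5 vinyl group exo on the envelope (endo would meet C12), the anti arrangement with H6 and H7 trans should result. C7 relative to C8, and hence the absolute sense, is set by the C8 stereocentre: the carbanion should approach anti to the C8–O bond with H8 eclipsing the C11–C12 bond (least allylic 1,3-strain), which is the crown-like transition state with O6, the C7 side chain and O8 all pseudo-equatorial and gives C11 trans to O8. The step needs lithiation at C6 and not at C13, C12, C15, C3 or C8, and [2,3] over [1,2] shift. C6 is the only O-bearing methylene on a CH= carbon; C13 and C12 are screened by the fully substituted C11 and the triisopropylsilyl group; C15–H and C3–H are held in the dioxane; and low temperature favours the concerted pathway. Quenching cold keeps the silyl groups from moving to the new C6 alkoxide.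

Step 15
Reactants: 23 (the ten-membered alcohol)
Product: 24 (3R,6R,7S,8S)-6-O-(3-methylbutanoyl) ester of 23
Conditions: (i-BuCO)2O (3 equiv), DMAP (0.3 equiv), Et3N, CH2Cl2, rt
Reagents that add atoms: 3-methylbutanoic anhydride, CC(C)CC(=O)OC(=O)CC(C)C
Why: DMAP-catalysed acylation of the only free hydroxyl; it also blocks O6 so that only O8 can lactonise later.

Step 16
Reactants: 24 (the C6 ester)
Product: 25 (3R,6R,7R,8S)-8,12-diol: 3,15-O-isopropylidene-6-O-(3-methylbutanoyl)germacra-1(10)E,4E,11(13)-triene-3,6,8,12,15-pentol
Conditions: TBAF (5 equiv), AcOH (5 equiv), THF, rt → 40 °C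
Reagents that add atoms: none
Why: Fluoride cleavage of both silyl ethers; buffering with acetic acid keeps the medium non-basic so that the C6 ester should not shift to O8 or O12, and the acetal is untouched.

Step 17
Reactants: 25 (the 8,12-diol)
Product: 28 (3R,6R,7R,8S)-3,15-O-isopropylidene-6-(3-methylbutanoyloxy)germacra-1(10)E,4E,11(13)-trien-12,8-olide, via hydroxy enal 26 (not isolated), via lactol 27 (not isolated)
Conditions: TEMPO (0.3 equiv), PhI(OAc)2 (3 equiv), CH2Cl2, rt
Reagents that add atoms: none
Why: Oxoammonium oxidation selects the primary allylic C12 alcohol; the enal is trapped by O8 as the five-membered lactol, which is oxidised on to the α-methylene-γ-lactone, the known oxidative lactonisation of 2-methylene-1,4-diols.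

Step 18
Reactants: 28 (the lactone acetal)
Product: 29 (3R,6R,7R,8S)-3,15-dihydroxy-6-(3-methylbutanoyloxy)germacra-1(10)E,4E,11(13)-trien-12,8-olide
Conditions: AcOH–H2O–THF (3:1:1), 40 °C
Reagents that add atoms: none
Why: Mild acid hydrolysis of the 1,3-dioxane acetal; the methylene lactone and the ester tolerate aqueous acetic acid.

Step 19
Reactants: 29 (the 3,15-diol)
Product: 30 (3R,6R,7R,8S)-3-hydroxy-6,15-bis(3-methylbutanoyloxy)germacra-1(10)E,4E,11(13)-trien-12,8-olide, CNP0317194.1
Conditions: i-BuCOCl (1.1 equiv), 2,4,6-collidine, CH2Cl2, −78 → −40 °C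
Reagents that add atoms: 3-methylbutanoyl chloride, CC(C)CC(=O)Cl
Why: Kinetically selective acylation of the primary allylic C15 hydroxyl over the hindered secondary C3 hydroxyl with an acid chloride and a hindered base at low temperature.

## Compound list

1 | triethyl phosphonoacetate | CCOC(=O)CP(=O)(OCC)OCC | starting material
2 | (chloromethoxy)triisopropylsilane | ClCO[Si](C(C)C)(C(C)C)C(C)C | starting material
3 | ethyl 2-(diethoxyphosphoryl)-3-[(triisopropylsilyl)oxy]propanoate (racemic) | CCOC(=O)C(CO[Si](C(C)C)(C(C)C)C(C)C)P(=O)(OCC)OCC | intermediate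
4 | geranyl acetate | CC(C)=CCC/C(C)=C/COC(C)=O | starting material
5 | (4E)-6-acetoxy-4-methylhex-4-enal | O=CCC/C(C)=C/COC(C)=O | intermediate
6 | (2S,4E)-6-acetoxy-4-methyl-2-[(phenylamino)oxy]hex-4-enal | O=C[C@@H](ONc1ccccc1)C/C(C)=C/COC(C)=O | intermediate
7 | ethyl (2E,4S,6E)-8-acetoxy-6-methyl-4-[(phenylamino)oxy]-2-{[(triisopropylsilyl)oxy]methyl}octa-2,6-dienoate | CCOC(=O)/C(CO[Si](C(C)C)(C(C)C)C(C)C)=C/[C@@H](ONc1ccccc1)C/C(C)=C/COC(C)=O | intermediate
8 | ethyl (2E,4S,6E)-8-acetoxy-4-hydroxy-6-methyl-2-{[(triisopropylsilyl)oxy]methyl}octa-2,6-dienoate | CCOC(=O)/C(CO[Si](C(C)C)(C(C)C)C(C)C)=C/[C@@H](O)C/C(C)=C/COC(C)=O | intermediate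
9 | ethyl (2E,4S,6E)-8-acetoxy-4-[(tert-butyldimethylsilyl)oxy]-6-methyl-2-{[(triisopropylsilyl)oxy]methyl}octa-2,6-dienoate | CCOC(=O)/C(CO[Si](C(C)C)(C(C)C)C(C)C)=C/[C@@H](O[Si](C)(C)C(C)(C)C)C/C(C)=C/COC(C)=O | intermediate
10 | (2Z,4S,6E)-4-[(tert-butyldimethylsilyl)oxy]-6-methyl-2-{[(triisopropylsilyl)oxy]methyl}octa-2,6-diene-1,8-diol | OC/C(CO[Si](C(C)C)(C(C)C)C(C)C)=C/[C@@H](O[Si](C)(C)C(C)(C)C)C/C(C)=C/CO | intermediate
11 | (2E,4S,6E)-4-[(tert-butyldimethylsilyl)oxy]-1,8-dichloro-6-methyl-2-{[(triisopropylsilyl)oxy]methyl}octa-2,6-diene | ClC/C(CO[Si](C(C)C)(C(C)C)C(C)C)=C/[C@@H](O[Si](C)(C)C(C)(C)C)C/C(C)=C/CCl | intermediate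
12 | 2,2-dimethyl-1,3-dioxan-5-one | CC1(C)OCC(=O)CO1 | starting material
13 | (R)-1-amino-2-(methoxymethyl)pyrrolidine (RAMP) | COC[C@H]1CCCN1N | starting material
14 | (2R)-N-(2,2-dimethyl-1,3-dioxan-5-ylidene)-2-(methoxymethyl)pyrrolidin-1-amine | CC1(C)OCC(CO1)=NN1CCC[C@@H]1COC | intermediate
15 | lithium azaenolate of 14 | CC1(C)OCC(=CO1)N([Li])N1CCC[C@@H]1COC | intermediate
16 | (2R)-N-[(4R)-4-{(2E,5S,6E)-5-[(tert-butyldimethylsilyl)oxy]-8-chloro-3-methyl-7-{[(triisopropylsilyl)oxy]methyl}octa-2,6-dien-1-yl}-2,2-dimethyl-1,3-dioxan-5-ylidene]-2-(methoxymethyl)pyrrolidin-1-amine | CC1(C)OCC(=NN2CCC[C@@H]2COC)[C@@H](C/C=C(C)/C[C@H](O[Si](C)(C)C(C)(C)C)/C=C(CO[Si](C(C)C)(C(C)C)C(C)C)/CCl)O1 | intermediate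
17 | (4R)-4-{(2E,5S,6E)-5-[(tert-butyldimethylsilyl)oxy]-8-chloro-3-methyl-7-{[(triisopropylsilyl)oxy]methyl}octa-2,6-dien-1-yl}-2,2-dimethyl-1,3-dioxan-5-one | CC1(C)OCC(=O)[C@@H](C/C=C(C)/C[C@H](O[Si](C)(C)C(C)(C)C)/C=C(CO[Si](C(C)C)(C(C)C)C(C)C)/CCl)O1 | intermediate
18 | ethyl (triphenylphosphoranylidene)acetate | CCOC(=O)C=P(c1ccccc1)(c1ccccc1)c1ccccc1 | starting material
19 | ethyl (2E)-2-[(4R)-4-{(2E,5S,6E)-5-[(tert-butyldimethylsilyl)oxy]-8-chloro-3-methyl-7-{[(triisopropylsilyl)oxy]methyl}octa-2,6-dien-1-yl}-2,2-dimethyl-1,3-dioxan-5-ylidene]acetate | CC1(C)OC/C(=C\C(=O)OCC)[C@@H](C/C=C(C)/C[C@H](O[Si](C)(C)C(C)(C)C)/C=C(CO[Si](C(C)C)(C(C)C)C(C)C)/CCl)O1 | intermediate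
20 | (2E)-2-[(4R)-4-{(2E,5S,6E)-5-[(tert-butyldimethylsilyl)oxy]-8-chloro-3-methyl-7-{[(triisopropylsilyl)oxy]methyl}octa-2,6-dien-1-yl}-2,2-dimethyl-1,3-dioxan-5-ylidene]ethan-1-ol | CC1(C)OC/C(=C\CO)[C@@H](C/C=C(C)/C[C@H](O[Si](C)(C)C(C)(C)C)/C=C(CO[Si](C(C)C)(C(C)C)C(C)C)/CCl)O1 | intermediate
21 | (3R,8S)-13-membered C6–O–C13 diallylic ether, 8-O-tert-butyldimethylsilyl, 12-O-triisopropylsilyl, 3,15-O-isopropylidene (C8 trans to C13, C3 trans to C6, C1=C10 E) | O1C/C(CO[Si](C(C)C)(C(C)C)C(C)C)=C/[C@@H](O[Si](C)(C)C(C)(C)C)C/C(C)=C/C[C@H]2OC(C)(C)OC/C2=C\C1 | intermediate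
22 | C6-lithio derivative of 21 (configuration at C6 undefined) | [Li]C1/C=C2\COC(C)(C)O[C@@H]2C/C=C(C)/C[C@H](O[Si](C)(C)C(C)(C)C)/C=C(CO[Si](C(C)C)(C(C)C)C(C)C)/CO1 | intermediate
23 | (3R,6R,7S,8S)-6-hydroxy-8-O-tert-butyldimethylsilyl-12-O-triisopropylsilyl-3,15-O-isopropylidene-germacra-1(10)E,4E,11(13)-triene | C=C(CO[Si](C(C)C)(C(C)C)C(C)C)[C@@H]1[C@@H](O[Si](C)(C)C(C)(C)C)C/C(C)=C/C[C@H]2OC(C)(C)OC/C2=C\[C@H]1O | intermediate
24 | (3R,6R,7S,8S)-6-O-(3-methylbutanoyl) ester of 23 | C=C(CO[Si](C(C)C)(C(C)C)C(C)C)[C@@H]1[C@@H](O[Si](C)(C)C(C)(C)C)C/C(C)=C/C[C@H]2OC(C)(C)OC/C2=C\[C@H]1OC(=O)CC(C)C | intermediate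
25 | (3R,6R,7R,8S)-3,15-O-isopropylidene-6-O-(3-methylbutanoyl)germacra-1(10)E,4E,11(13)-triene-3,6,8,12,15-pentol | C=C(CO)[C@@H]1[C@@H](O)C/C(C)=C/C[C@H]2OC(C)(C)OC/C2=C\[C@H]1OC(=O)CC(C)C | intermediate
26 | (3R,6R,7R,8S)-12-aldehyde of 25 (8-hydroxy enal) | C=C(C=O)[C@@H]1[C@@H](O)C/C(C)=C/C[C@H]2OC(C)(C)OC/C2=C\[C@H]1OC(=O)CC(C)C | intermediate
27 | 8,12-lactol of 26 (C12 epimers) | C=C1C(O)O[C@H]2C/C(C)=C/C[C@H]3OC(C)(C)OC/C3=C\[C@@H](OC(=O)CC(C)C)[C@H]12 | intermediate
28 | (3R,6R,7R,8S)-3,15-O-isopropylidene-6-(3-methylbutanoyloxy)germacra-1(10)E,4E,11(13)-trien-12,8-olide | C=C1C(=O)O[C@H]2C/C(C)=C/C[C@H]3OC(C)(C)OC/C3=C\[C@@H](OC(=O)CC(C)C)[C@H]12 | intermediate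
29 | (3R,6R,7R,8S)-3,15-dihydroxy-6-(3-methylbutanoyloxy)germacra-1(10)E,4E,11(13)-trien-12,8-olide | C=C1C(=O)O[C@H]2C/C(C)=C/C[C@@H](O)/C(CO)=C/[C@@H](OC(=O)CC(C)C)[C@H]12 | intermediate
30 | (3R,6R,7R,8S)-3-hydroxy-6,15-bis(3-methylbutanoyloxy)germacra-1(10)E,4E,11(13)-trien-12,8-olide (CNP0317194.1) | C=C1C(=O)O[C@H]2C/C(C)=C/C[C@@H](O)/C(COC(=O)CC(C)C)=C/[C@@H](OC(=O)CC(C)C)[C@H]12 | target

## Step count and risk

Total: 19 steps. Longest linear sequence: 17 steps (from 4 to 30, steps 2–7 and 9–19); steps 1 and 8 are side branches.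

Least certain steps:

Step 14 (key step). Three things may go wrong:
- Lithiation could occur at C13 (or C12, C15) and not at C6, leading to the isomeric shift onto C4 or to a [1,2] shift.
- The C6 anion could undergo 1,4-elimination with loss of the cis C15 acetal oxygen, opening the dioxane.
- Facial discrimination at C7 by the C8 silyloxy group could be poor, because it depends on one macrocycle conformation dominating.

Fallback: it sets out from 20 and comes back at 23. Oxidation of 20 with MnO2 would give the enal (2E)-2-[(4R)-4-{(2E,5S,6E)-5-[(tert-butyldimethylsilyl)oxy]-8-chloro-3-methyl-7-{[(triisopropylsilyl)oxy]methyl}octa-2,6-dien-1-yl}-2,2-dimethyl-1,3-dioxan-5-ylidene]acetaldehyde F1. CrCl2 in THF at high dilution would then turn the C13 chloride into an allylchromium species that adds through C7 to the C6 aldehyde (Nozaki–Hiyama–Kishi-type intramolecular allylation). This forms the same C6–C7 bond with the anti preference of that reaction and gives 23 directly, with no carbanion at C6.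

Step 9. The azaenolate may fail to discriminate between the two allylic chlorides of 11 (attack at C13, or double alkylation), and the chloride may need a temperature at which auxiliary control erodes.

Fallback: it sets out from 9 and comes back at 16.
- Ethanolysis of the acetate (K2CO3, EtOH, 0 °C) would give ethyl (2E,4S,6E)-4-[(tert-butyldimethylsilyl)oxy]-8-hydroxy-6-methyl-2-{[(triisopropylsilyl)oxy]methyl}octa-2,6-dienoate F2.
- CBr4/PPh3 would give the corresponding 8-bromide F3, which has a single reactive electrophilic site beside a hindered ester.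
- Alkylation of 15 with F3 at −100 °C would give the hydrazone ester F4.
- i-Bu2AlH at −78 °C would reduce only the ester to the hydrazone allylic alcohol F5.
- MsCl/LiCl/collidine would convert F5 into 16.

Step 3. The olefination with the α-branched phosphonate may lose E selectivity, the phosphonate anion may eliminate silanolate, and the α-anilinooxy aldehyde may racemise while the slower reagent reacts.

Fallback: it sets out from 5 (with 18 and 2) and comes back at 7. C-alkylation of 18 (two equivalents, the second as base) with 2 would give the disubstituted stabilised ylide ethyl 2-(triphenylphosphoranylidene)-3-[(triisopropylsilyl)oxy]propanoate F6. After the same aminoxylation of 5 to 6, a Wittig reaction with F6 under neutral conditions would give 7; disubstituted stabilised ylides are reliably E-selective and need no base.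

Step 11. The α-alkoxy ketone 17 may epimerise at C3 before it is olefinated, and geometric control at C4=C5 rests on allylic strain alone.

Fallback: it sets out from 17 and comes back at 20. Addition of CH2=CHMgBr with CeCl3 at −78 °C would give the tertiary allylic alcohol 4-{(2E,5S,6E)-5-[(tert-butyldimethylsilyl)oxy]-8-chloro-3-methyl-7-{[(triisopropylsilyl)oxy]methyl}octa-2,6-dien-1-yl}-5-ethenyl-2,2-dimethyl-1,3-dioxan-5-ol F7 (both C4 epimers). Catalytic Ph3SiOReO3 in Et2O at low temperature would effect the 1,3-transposition to the primary allylic alcohol with the trisubstituted alkene. This equilibrium should favour C6 trans to C3, giving 20 and bypassing step 12.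

## Further compounds

F1 | step 14 | (2E)-2-[(4R)-4-{(2E,5S,6E)-5-[(tert-butyldimethylsilyl)oxy]-8-chloro-3-methyl-7-{[(triisopropylsilyl)oxy]methyl}octa-2,6-dien-1-yl}-2,2-dimethyl-1,3-dioxan-5-ylidene]acetaldehyde | CC1(C)OC/C(=C\C=O)[C@@H](C/C=C(C)/C[C@H](O[Si](C)(C)C(C)(C)C)/C=C(CO[Si](C(C)C)(C(C)C)C(C)C)/CCl)O1
F2 | step 9 | ethyl (2E,4S,6E)-4-[(tert-butyldimethylsilyl)oxy]-8-hydroxy-6-methyl-2-{[(triisopropylsilyl)oxy]methyl}octa-2,6-dienoate | CCOC(=O)/C(CO[Si](C(C)C)(C(C)C)C(C)C)=C/[C@@H](O[Si](C)(C)C(C)(C)C)C/C(C)=C/CO
F3 | step 9 | ethyl (2E,4S,6E)-8-bromo-4-[(tert-butyldimethylsilyl)oxy]-6-methyl-2-{[(triisopropylsilyl)oxy]methyl}octa-2,6-dienoate | CCOC(=O)/C(CO[Si](C(C)C)(C(C)C)C(C)C)=C/[C@@H](O[Si](C)(C)C(C)(C)C)C/C(C)=C/CBr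
F4 | step 9 | ethyl (2E,4S,6E)-4-[(tert-butyldimethylsilyl)oxy]-8-[(4R)-5-{[(2R)-2-(methoxymethyl)pyrrolidin-1-yl]imino}-2,2-dimethyl-1,3-dioxan-4-yl]-6-methyl-2-{[(triisopropylsilyl)oxy]methyl}octa-2,6-dienoate | CC1(C)OCC(=NN2CCC[C@@H]2COC)[C@@H](C/C=C(C)/C[C@H](O[Si](C)(C)C(C)(C)C)/C=C(CO[Si](C(C)C)(C(C)C)C(C)C)/C(=O)OCC)O1
F5 | step 9 | (2Z,4S,6E)-4-[(tert-butyldimethylsilyl)oxy]-8-[(4R)-5-{[(2R)-2-(methoxymethyl)pyrrolidin-1-yl]imino}-2,2-dimethyl-1,3-dioxan-4-yl]-6-methyl-2-{[(triisopropylsilyl)oxy]methyl}octa-2,6-dien-1-ol | CC1(C)OCC(=NN2CCC[C@@H]2COC)[C@@H](C/C=C(C)/C[C@H](O[Si](C)(C)C(C)(C)C)/C=C(CO[Si](C(C)C)(C(C)C)C(C)C)/CO)O1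
F6 | step 3 | ethyl 2-(triphenylphosphoranylidene)-3-[(triisopropylsilyl)oxy]propanoate | CCOC(=O)C(CO[Si](C(C)C)(C(C)C)C(C)C)=P(c1ccccc1)(c1ccccc1)c1ccccc1
F7 | step 11 | (4R)-4-{(2E,5S,6E)-5-[(tert-butyldimethylsilyl)oxy]-8-chloro-3-methyl-7-{[(triisopropylsilyl)oxy]methyl}octa-2,6-dien-1-yl}-5-ethenyl-2,2-dimethyl-1,3-dioxan-5-ol (C5 of the dioxane as both epimers) | CC1(C)OCC(O)(C=C)[C@@H](C/C=C(C)/C[C@H](O[Si](C)(C)C(C)(C)C)/C=C(CO[Si](C(C)C)(C(C)C)C(C)C)/CCl)O1
A1 | alternative 1 | open-chain C8–C9 epoxide / C10 (E)-vinyl iodide / C12 methyl ester, 3-O-tert-butyldiphenylsilyl, 6-O- and 15-O-tert-butyldimethylsilyl | I/C(C)=C/C[C@@H](O[Si](c1ccccc1)(c1ccccc1)C(C)(C)C)/C(CO[Si](C)(C)C(C)(C)C)=C/[C@@H](O[Si](C)(C)C(C)(C)C)[C@H](CC(=O)OC)[C@@H]1CO1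
A2 | alternative 1 | ten-membered trans-8,12-lactone lacking the C13 methylene, tris-silyl ether | C1C(=O)O[C@H]2C/C(C)=C/C[C@@H](O[Si](c3ccccc3)(c3ccccc3)C(C)(C)C)/C(CO[Si](C)(C)C(C)(C)C)=C/[C@@H](O[Si](C)(C)C(C)(C)C)[C@H]12
A3 | alternative 2 | trans-fused eudesma-1,3,11(13)-trien-12,8-olide, 3-silyl dienol ether, 15-O-tert-butyldimethylsilyl, 6-O-(3-methylbutanoyl) | C=C1C(=O)O[C@H]2C[C@@]3(C)C=CC(O[Si](C)(C)C(C)(C)C)=C(CO[Si](C)(C)C(C)(C)C)[C@@H]3[C@@H](OC(=O)CC(C)C)[C@H]12
A4 | alternative 2 | 3-silyloxy germacra-1(10),2,4,11(13)-tetraen-12,8-olide (C2=C3 cis in the ring) | C=C1C(=O)O[C@H]2C/C(C)=C/C=C(O[Si](C)(C)C(C)(C)C)\C(CO[Si](C)(C)C(C)(C)C)=C\[C@@H](OC(=O)CC(C)C)[C@H]12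
A5 | alternative 3 | open-chain C6 aldehyde with terminal C4≡C5 alkyne, 3-O-tert-butyldiphenylsilyl, 8-O- and 12-O-tert-butyldimethylsilyl | C#C[C@H](O[Si](c1ccccc1)(c1ccccc1)C(C)(C)C)C/C=C(\C)C[C@H](O[Si](C)(C)C(C)(C)C)[C@H](C=O)C(=C)CO[Si](C)(C)C(C)(C)C
A6 | alternative 3 | ten-membered (1(10)E)-en-4-yne with free C6 hydroxyl | O[C@@H]1C#C[C@H](O[Si](c2ccccc2)(c2ccccc2)C(C)(C)C)C/C=C(\C)C[C@H](O[Si](C)(C)C(C)(C)C)[C@H]1C(=C)CO[Si](C)(C)C(C)(C)C
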